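Whatever happens in these flasks, each X charged stays counted, as X, as G or as something unread, and you can keep the same books on Q, which goes in as a fixed charge.

all flasks: X 0.50 M

|  | Q | D | remark | time |
|---|---|---|---|---|
| south-west | 0.40 equiv | 2.5 equiv | run made earlier |  |
| north-east | 1.9 equiv | 2.5 equiv | run made earlier |  |
| Saturday's | 0.300 equiv | 2.50 equiv |  | 5.0 min |
| Monday's | 0.600 equiv | 2.50 equiv |  | 5.0 min |
| Tuesday's | 1.20 equiv | 2.50 equiv |  | 5.0 min |

| run | time / min | X / % | G / % |
|---|---|---|---|
| south-west | 0.333 | 94.8 | 5.3 |
| south-west | 0.833 | 91.9 | 9.1 |
| south-west | 1.50 | 84.9 | 13.4 |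
| south-west | 2.50 | 73.5 | 19.6 |
| north-east | 0.333 | 92.5 | 5.5 |
| north-east | 0.833 | 85.2 | 13.3 |
| north-east | 1.50 | 76.5 | 25.4 |
| north-east | 2.50 | 61.6 | 34.0 |

(scatter of a reading: 1 percentage point)

- part of the X that has reacted at the end, Saturday's
- part of the X that has reacted at the end, Monday's
- part of the X that has reacted at the end, Tuesday's
- what raising the equivalents of Q from its lowest to its highest value here does to the part of the X that has reacted (changes below 5 percentage points count as none) (no change / it rises / it falls)

- the analysis behind the earlier runs scatters by 1 percentage point, standard deviation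

Read the two tables row against row. In the early rows X and G add up to about the charge, but in the last row the south-west run falls short by 6.9 percentage points and the north-east run by 4.4 points, so as a reading, with 1 point of scatter on each number, something besides G is taking X. The G column then gives a pace: the south-west run made 19.6% of G by 2.50 min, which is 0.0784 min⁻¹ in equivalents per minute.

Now I add an assumption of my own, that one Q is spent per G. Saturday's charge over that pace gives 3.83 min, the lasting time of Q, which is shorter than the 5.0 min asked, so I expect the Q of Saturday's flask to last less than the time asked. Monday's charge at the same pace lasts 7.65 min, longer than the time asked, and should leave 34.7% of its Q at the end. Tuesday's charge at the north-east pace lasts 8.82 min. This reckoning gives me a time for Q and no conversions.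

The forecast gives 39%, 47% and 56% for Saturday's, Monday's and Tuesday's, and on raising Q says it rises, with the caveat that “Q may be consumed stoichiometrically”.

The flask gives 38.3%, 41.9% and 50.5%, and it rises by 12 points, so the forecast stands 5.1 points high on Monday's and 5.5 points high on Tuesday's.

    J + Q ⇌ E (K = 1800 M⁻¹, k = 8.80 M⁻¹ min⁻¹)
    X + J → Z (k = 0.540 M⁻¹ min⁻¹)
    L + J ⇌ D, settled at all times (K = 3300 M⁻¹)
    X + L → J + G (k = 10.0 M⁻¹ min⁻¹)

Saturday's flask still holds 8.66% of its Q at 5.00 min, past the lasting time, having spent 1.03 Q per G. Monday's flask holds 16.8%, less than the 34.7% reckoned, having spent 1.48 Q per G. The neighbour is Saturday's flask stopped at 3.0 min, where the lasting time leaves 21.7% of the Q; that flask holds 27.3% of its Q, with 26.6% of its X reacted.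

(The runs were generated by integration with constants of no real substance; the scatter is artificial.)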